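If you want to know what this flask holds at 15 min, count how often its catalyst goes round.

| setting | green | red | flask |
|---|---|---|---|
| solid substrate | 20 mM | 20 mM | 20 mM |
| gas | 3 mM (held) | 3 mM (held) | 3.0 mM (held) |
| free catalyst | 1.7 mM | 2.5 mM | 3.4 mM |
| remark | run made earlier | run made earlier |  |
| time |  |  | 15 min |

| run | time / min | target / % |
|---|---|---|
| green | 3.00 | 3.3 |
| green | 6.00 | 11.6 |
| green | 10.0 | 24.6 |
| green | 12.0 | 30.6 |
| green | 15.0 | 40.0 |
| green | 20.0 | 57.6 |
| red | 3.00 | 5.1 |
| red | 6.00 | 14.9 |
| red | 10.0 | 29.7 |
| red | 12.0 | 37.8 |
| red | 15.0 | 49.3 |
| red | 20.0 | 68.4 |

(readings scatter by 0.3 percentage points)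

- as a solid, counted per litre of solution: solid substrate
- at the start none of the gas is in solution
- at the start none of the solid substrate is in solution

1. target at 15 min, in percent of the solid substrate charged
2. the change that raises the amount of target at 15 min, in percent of the solid substrate charged most ("none" if none brings more than 2 percentage points) (spring / noon / dusk / winter / none)
3. amount of target at 15 min, in percent of the solid substrate charged, after spring

- spring: doubling the saturation concentration of gas, all else as stated
- noon: doubling the solubility of the solid substrate, all else as stated
- dusk: doubling the transfer coefficient of the gas, all else as stated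
- winter: doubling the amount of free catalyst, all else as stated

Take the mean rate of target from 10.0 min to 20.0 min in each run, as read from the readings, and divide the catalyst charged by it:

green: rate 0.660 mM min⁻¹, cycle time 2.58 min

red: rate 0.774 mM min⁻¹, cycle time 3.23 min

This cycle time, the catalyst charged divided by the mean rate of target, is the inverse of the turnover frequency. Running the red rate back to zero reads a lag of 2.33 min.

Now take two extremes for the asked flask. If it kept the red cycle time, its rate would grow with the catalyst and give 66.7%. If it kept the red rate, it would repeat the red 49.3%. I expect the real flask between them, because from green to red the rate read rose 1.17 times, less than the 1.47 times of the catalyst, yet it did rise.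

My own reckoning extends the straight line of cycle time against catalyst:

flask: cycle time 3.97 min, rate 0.857 mM min⁻¹, target 54.3%

Both runs had the same gas and solid substrate, so neither setting was varied between them, and I name no change. The forecast says 57%, more than my 54.3%, names spring and expects 90% after it, on this ground: “Gas transfer is the larger resistance”.

The flask gives 55.4%. The best change is noon, which gains 36 percentage points, while spring gains 2.5 points and reaches 57.9%.

    coupling partner + free catalyst → catalyst intermediate A (k = 6.30 M⁻¹ s⁻¹)
    starting material + catalyst intermediate A → catalyst intermediate B (k = 3.40 M⁻¹ s⁻¹)
    catalyst intermediate B → free catalyst + target (k = 0.260 s⁻¹)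
    gas ⇌ coupling partner, rate k4*(csat - [coupling partner]) (kL = 0.0300 s⁻¹)
    solid substrate ⇌ starting material, rate k5*(cs5 - [starting material]) while solid is left; crystals form when [starting material] > cs5 (solubility = 11.0 mM, k = 0.00150 s⁻¹)

From half time to the end the flask made target at 0.839 mM min⁻¹, a cycle time of 4.05 min. Take the neighbour with 1.4 mM of free catalyst. The same line gives it a cycle time of 2.33 min, and with the green lag of 2.55 min it gives 37.4%. The neighbour gives 35.8%, and 64% of its charged solid substrate is still there, solid or dissolved.

(Readings and results come from a simulation with constants of no real substance; scatter was added.)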